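**Retrosynthetic overview**

1. Locants: ring A = C1–C4, C4a, C8a (enone, C2=O, gem‑dimethyl C4); ring B = C4a, C5–C8, C8a (C7 methyl, quaternary C8); side chain C1'–C6' with the stereocentre at C3'. The sulfate, the silyl ether and the side‑chain alkene are adjusted last; the enone is unmasked from a 3‑ethoxy dienol ether.
2. Key disconnection: ring B is cut at C5–C6 and at C8–C8a. This gives ring A as the methylidene vinylogous ester 27 (from a dimedone enol ether) and the open‑chain bromide 22, which carries C6, C7, C8 and the whole side chain.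
3. Forward, one flask joins them: copper‑catalysed conjugate addition (C5–C6), O‑triflation of the enolate so formed, and 6‑exo Mizoroki–Heck closure (C8–C8a). Ring A exists first; ring B is formed in the key step.
4. Enabling feature: the α‑methylidene ketone C5=C4a–C8a=O of ring A is an acceptor at C5. The single enolate it gives (C4a=C8a–O) turns C8a into an alkenyl electrophile, three atoms away from the alkene that becomes quaternary C8.
5. Bromide 22 comes from hydroxy ester 1 (C7), zirconium‑catalysed carboalumination (E‑alkene) and Negishi coupling with iodide 18; the C3' stereocentre of 18 is set by auxiliary‑controlled hydroxymethylation.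

Key step: step 16

Remark: the target is drawn as the free hydrogen sulfate. Sulfation first gives the pyridinium salt, and a short contact with a sulfonic acid resin (H form) at 0 °C is assumed to give the acid as drawn; for storage it would be neutralised to the sodium salt.

**Route**

Step 1
Reactants: 1 methyl (R)-3-hydroxy-2-methylpropanoate
Product: 2 methyl (R)-3-[(tert-butyldimethylsilyl)oxy]-2-methylpropanoate
Conditions: TBSCl, imidazole, CH2Cl2, 0 °C to rt
Reagents that add atoms: tert-butyldimethylsilyl chloride, CC(C)(C)[Si](C)(C)Cl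
Why: Standard silyl ether formation at the primary alcohol should leave the ester and the future C7 stereocentre untouched.

Step 2
Reactants: 2 methyl (R)-3-[(tert-butyldimethylsilyl)oxy]-2-methylpropanoate
Product: 3 (R)-3-[(tert-butyldimethylsilyl)oxy]-2-methylpropanal
Conditions: i-Bu2AlH, CH2Cl2, −78 °C; aq. KNaC4H4O6 work-up; crude aldehyde used at once
Reagents that add atoms: none
Why: Half-reduction of the ester stops at the aldehyde because the tetrahedral aluminate is stable at −78 °C, and the α-stereocentre should survive if the aldehyde is not stored.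

Step 3
Reactants: 3 (R)-3-[(tert-butyldimethylsilyl)oxy]-2-methylpropanal
Product: 4 (S)-tert-butyldimethyl[(2-methylbut-3-yn-1-yl)oxy]silane
Conditions: dimethyl (1-diazo-2-oxopropyl)phosphonate, K2CO3, MeOH, 0 °C to rt
Reagents that add atoms: dimethyl (1-diazo-2-oxopropyl)phosphonate, COP(=O)(OC)C(=[N+]=[N-])C(C)=O
Why: Seyferth–Gilbert homologation under these mild conditions should convert the α-branched aldehyde into the terminal alkyne without epimerisation.

Step 4
Reactants: 4 (S)-tert-butyldimethyl[(2-methylbut-3-yn-1-yl)oxy]silane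
Product: 6 tert-butyl{[(2S,3E)-4-iodo-2,3-dimethylbut-3-en-1-yl]oxy}dimethylsilane, via alkenylalane 5 (not isolated)
Conditions: AlMe3 (3 equiv), Cp2ZrCl2 (0.3 equiv), CH2Cl2, 0 °C to rt; then I2, THF, −30 °C
Reagents that add atoms: trimethylaluminium, C[Al](C)C; iodine, II
Why: Zirconium-catalysed carboalumination adds methyl and aluminium syn across the alkyne (methyl to the internal carbon), and iodinolysis with retention should give the E-alkenyl iodide as one geometric isomer.

Step 5
Reactants: 7 (S)-4-benzyloxazolidin-2-one; 8 pent-4-enoyl chloride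
Product: 10 (S)-4-benzyl-3-(pent-4-enoyl)oxazolidin-2-one, via lithiated oxazolidinone 9 (not isolated)
Conditions: n-BuLi, THF, −78 °C; then 8, −78 °C to 0 °C
Reagents that add atoms: none
Why: N-Acylation of the lithiated oxazolidinone with the acid chloride installs the chiral auxiliary.

Step 6
Reactants: 10 (S)-4-benzyl-3-(pent-4-enoyl)oxazolidin-2-one
Product: 12 (S)-4-benzyl-3-[(R)-2-(hydroxymethyl)pent-4-enoyl]oxazolidin-2-one, via titanium enolate 11 (not isolated)
Conditions: TiCl4, i-Pr2NEt, CH2Cl2, 0 °C; then 1,3,5-trioxane, TiCl4, 0 °C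
Reagents that add atoms: 1,3,5-trioxane, C1OCOCO1
Why: Aldol-type hydroxymethylation of the chelated Z titanium enolate with TiCl4-activated formaldehyde takes place on the face opposite the benzyl group and so sets the future C3' stereocentre.

Step 7
Reactants: 12 (S)-4-benzyl-3-[(R)-2-(hydroxymethyl)pent-4-enoyl]oxazolidin-2-one
Product: 13 (S)-4-benzyl-3-[(R)-2-{[(tert-butyldiphenylsilyl)oxy]methyl}pent-4-enoyl]oxazolidin-2-one
Conditions: TBDPSCl, imidazole, CH2Cl2, 0 °C to rt
Reagents that add atoms: tert-butyldiphenylsilyl chloride, CC(C)(C)[Si](Cl)(c1ccccc1)c1ccccc1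
Why: Silylation of the primary alcohol gives a robust ether that should last until step 19.

Step 8
Reactants: 13 (S)-4-benzyl-3-[(R)-2-{[(tert-butyldiphenylsilyl)oxy]methyl}pent-4-enoyl]oxazolidin-2-one
Product: 14 (S)-2-{[(tert-butyldiphenylsilyl)oxy]methyl}pent-4-en-1-ol
Conditions: LiBH4, MeOH (1 equiv), Et2O, 0 °C
Reagents that add atoms: none
Why: Reductive cleavage of the N-acyl oxazolidinone gives the primary alcohol and removes the epimerisable α-proton before any basic step.

Step 9
Reactants: 14 (S)-2-{[(tert-butyldiphenylsilyl)oxy]methyl}pent-4-en-1-ol; 15 3-bromofuran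
Product: 17 (S)-2-{[(tert-butyldiphenylsilyl)oxy]methyl}-5-(furan-3-yl)pentan-1-ol, via bis-boron adduct 16 (not isolated)
Conditions: 9-BBN (2.2 equiv), THF, 0 °C to rt; then 15, Pd(dppf)Cl2 (5 mol %), K3PO4, H2O, DMF, 50 °C
Reagents that add atoms: none
Why: B-Alkyl Suzuki–Miyaura coupling (anti-Markovnikov hydroboration of the terminal alkene, then palladium-catalysed coupling with the bromofuran) attaches the furan; the free hydroxyl only consumes one extra equivalent of borane.

Step 10
Reactants: 17 (S)-2-{[(tert-butyldiphenylsilyl)oxy]methyl}-5-(furan-3-yl)pentan-1-ol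
Product: 18 (R)-tert-butyl{[5-(furan-3-yl)-2-(iodomethyl)pentyl]oxy}diphenylsilane
Conditions: I2, PPh3, imidazole, CH2Cl2, 0 °C to rt
Reagents that add atoms: iodine, II
Why: Appel-type iodination converts the primary alcohol into the iodide under neutral conditions that the furan and silyl ether tolerate.

Step 11
Reactants: 18 (R)-tert-butyl{[5-(furan-3-yl)-2-(iodomethyl)pentyl]oxy}diphenylsilane; 6 tert-butyl{[(2S,3E)-4-iodo-2,3-dimethylbut-3-en-1-yl]oxy}dimethylsilane
Product: 20 tert-butyl{[(2S,3E,6S)-6-{[(tert-butyldiphenylsilyl)oxy]methyl}-9-(furan-3-yl)-2,3-dimethylnon-3-en-1-yl]oxy}dimethylsilane, via alkylzinc iodide 19 (not isolated)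
Conditions: Zn dust, LiCl, THF, 40 °C; then 6, Pd(PPh3)4 (5 mol %), THF, rt to 45 °C
Reagents that add atoms: none
Why: Negishi coupling of the primary alkylzinc with the alkenyl iodide joins sp3 and sp2 carbons with retention of the E geometry.

Step 12
Reactants: 20 tert-butyl{[(2S,3E,6S)-6-{[(tert-butyldiphenylsilyl)oxy]methyl}-9-(furan-3-yl)-2,3-dimethylnon-3-en-1-yl]oxy}dimethylsilane
Product: 21 (2S,3E,6S)-6-{[(tert-butyldiphenylsilyl)oxy]methyl}-9-(furan-3-yl)-2,3-dimethylnon-3-en-1-ol
Conditions: PPTS (0.2 equiv), MeOH, CH2Cl2, rt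
Reagents that add atoms: none
Why: Acid-catalysed methanolysis cleaves the primary TBS ether much faster than the bulkier TBDPS ether (selective desilylation).

Step 13
Reactants: 21 (2S,3E,6S)-6-{[(tert-butyldiphenylsilyl)oxy]methyl}-9-(furan-3-yl)-2,3-dimethylnon-3-en-1-ol
Product: 22 {[(2S,4E,6S)-7-bromo-2-[3-(furan-3-yl)propyl]-5,6-dimethylhept-4-en-1-yl]oxy}(tert-butyl)diphenylsilane
Conditions: CBr4, PPh3, CH2Cl2, 0 °C
Reagents that add atoms: carbon tetrabromide, BrC(Br)(Br)Br
Why: Appel bromination of the primary alcohol is neutral and should leave the trisubstituted alkene and the furan intact.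

Step 14
Reactants: 23 3-ethoxy-5,5-dimethylcyclohex-2-en-1-one
Product: 25 6-[(dimethylamino)methyl]-3-ethoxy-5,5-dimethylcyclohex-2-en-1-one (racemic), via lithium dienolate 24 (not isolated)
Conditions: LiN(i-Pr)2, THF, −78 °C; then Me2N=CH2 I, −78 °C to rt
Reagents that add atoms: N,N-dimethylmethylideneammonium iodide, C=[N+](C)C.[I-]
Why: Kinetic deprotonation of the vinylogous ester at C6 and Mannich reaction with the preformed iminium salt place the carbon that becomes C5.

Step 15
Reactants: 25 6-[(dimethylamino)methyl]-3-ethoxy-5,5-dimethylcyclohex-2-en-1-one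
Product: 27 3-ethoxy-5,5-dimethyl-6-methylidenecyclohex-2-en-1-one, via ammonium iodide 26 (not isolated)
Conditions: MeI, Et2O, rt; then DBU, CH2Cl2, 0 °C; used at once
Reagents that add atoms: none
Why: Quaternisation and base-induced elimination of the β-ammonium ketone (Hofmann-type E1cB) unveil the α-methylidene ketone.

Step 16
Reactants: 22 {[(2S,4E,6S)-7-bromo-2-[3-(furan-3-yl)propyl]-5,6-dimethylhept-4-en-1-yl]oxy}(tert-butyl)diphenylsilane; 27 3-ethoxy-5,5-dimethyl-6-methylidenecyclohex-2-en-1-one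
Product: 31 tert-butyl{[(2S,3E)-4-[(1S,2R)-7-ethoxy-1,2,5,5-tetramethyl-1,2,3,4,5,6-hexahydronaphthalen-1-yl]-2-[3-(furan-3-yl)propyl]but-3-en-1-yl]oxy}diphenylsilane, via Grignard reagent 28 (not isolated), via magnesium enolate 29 (not isolated), via dienyl triflate 30 (not isolated)
Conditions: Mg, THF, 35 °C; CuBr·SMe2 (10 mol %), 27, THF, −78 to −30 °C; N-(5-chloropyridin-2-yl)bis(trifluoromethanesulfonyl)imide, −78 °C to rt; then Pd(OAc)2 (10 mol %), 1,3-bis(diphenylphosphino)propane (12 mol %), 1,2,2,6,6-pentamethylpiperidine, DMA, 75 °C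
Reagents that add atoms: none
Why: The Grignard reagent from 22 adds under copper catalysis to the methylidene carbon of 27 (1,4-addition to an α-methylidene ketone), which forms C5–C6 and one regiodefined enolate (C4a=C8a–O) that the triflimide O-sulfonylates to dienyl triflate 30; zerovalent palladium then inserts into the C8a–O bond, the alkenylpalladium adds across the E-trisubstituted alkene and β-hydride loss toward C2' frees the catalyst. The closest known reaction types are one-pot conjugate addition–enolate triflation–cross-coupling sequences and the intramolecular Mizoroki–Heck reaction of alkenyl triflates that forms quaternary carbons. Ring B is closed in the 6-exo-trig mode at the C8–C8a bond. The only new stereocentre, C8, is set in the migratory insertion: ring B develops as a half-chair with the C7 methyl equatorial, and the palladium-bearing C1' must lie pseudo-axial (coplanar with Pd–C8a) with the C8 methyl pseudo-equatorial, which places the side chain cis to the C7 methyl as in the target, whereas attack on the other alkene face needs a boat-like ring B or an axial C7 methyl that eclipses the C8 methyl. The step needs 1,4- over 1,2-addition (copper catalysis and the unhindered methylidene terminus secure it), O- over C-sulfonylation, exo over endo closure, and β-hydride loss only toward C2' (C8 is quaternary); the hindered amine base should suppress re-addition of palladium hydride that could move the alkene toward C3'. The E geometry of the alkene keeps the substituent cis to C7 on C1' a hydrogen, so the tether carbon C6 meets no allylic strain in this transition state.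

Step 17
Reactants: 31 tert-butyl{[(2S,3E)-4-[(1S,2R)-7-ethoxy-1,2,5,5-tetramethyl-1,2,3,4,5,6-hexahydronaphthalen-1-yl]-2-[3-(furan-3-yl)propyl]but-3-en-1-yl]oxy}diphenylsilane
Product: 32 (4aS,7R,8S)-8-[(1E,3S)-3-{[(tert-butyldiphenylsilyl)oxy]methyl}-6-(furan-3-yl)hex-1-en-1-yl]-4,4,7,8-tetramethyl-4,4a,5,6,7,8-hexahydronaphthalen-2(3H)-one
Conditions: 1 M HCl, THF, 0 °C to rt
Reagents that add atoms: water, O
Why: Acid hydrolysis of the dienol ether (the unmasking step of a Stork–Danheiser sequence) gives the conjugated enone; C4a is set by axial protonation of the dienol terminus through the half-chair with the C7 methyl equatorial, which puts H-4a trans-diaxial to H-7, and this epimer is also the more stable one, though the preference is expected to be moderate.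

Step 18
Reactants: 32 (4aS,7R,8S)-8-[(1E,3S)-3-{[(tert-butyldiphenylsilyl)oxy]methyl}-6-(furan-3-yl)hex-1-en-1-yl]-4,4,7,8-tetramethyl-4,4a,5,6,7,8-hexahydronaphthalen-2(3H)-one
Product: 33 (4aS,7R,8R)-8-[(3S)-3-{[(tert-butyldiphenylsilyl)oxy]methyl}-6-(furan-3-yl)hexyl]-4,4,7,8-tetramethyl-4,4a,5,6,7,8-hexahydronaphthalen-2(3H)-one
Conditions: 2-nitrobenzenesulfonyl hydrazide (excess), Et3N, CH2Cl2, rt
Reagents that add atoms: none
Why: Diimide reduction transfers two hydrogens in a concerted syn fashion to the isolated 1,2-disubstituted alkene and should leave the conjugated trisubstituted enone, the furan and the silyl ether untouched.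

Step 19
Reactants: 33 (4aS,7R,8R)-8-[(3S)-3-{[(tert-butyldiphenylsilyl)oxy]methyl}-6-(furan-3-yl)hexyl]-4,4,7,8-tetramethyl-4,4a,5,6,7,8-hexahydronaphthalen-2(3H)-one
Product: 34 (4aS,7R,8R)-8-[(3S)-6-(furan-3-yl)-3-(hydroxymethyl)hexyl]-4,4,7,8-tetramethyl-4,4a,5,6,7,8-hexahydronaphthalen-2(3H)-one
Conditions: Bu4NF, AcOH (1:1), THF, rt
Reagents that add atoms: none
Why: Fluoride-mediated desilylation, buffered with acetic acid so that the enone is not deprotonated at C4a.

Step 20
Reactants: 34 (4aS,7R,8R)-8-[(3S)-6-(furan-3-yl)-3-(hydroxymethyl)hexyl]-4,4,7,8-tetramethyl-4,4a,5,6,7,8-hexahydronaphthalen-2(3H)-one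
Product: 36 (2S)-5-(furan-3-yl)-2-{2-[(1R,2R,4aS)-1,2,5,5-tetramethyl-7-oxo-1,2,3,4,4a,5,6,7-octahydronaphthalen-1-yl]ethyl}pentyl hydrogen sulfate, via pyridinium sulfate 35 (not isolated)
Conditions: SO3·pyridine, pyridine, 0 °C to rt; then sulfonic acid resin (H form), MeOH, 0 °C
Reagents that add atoms: sulfur trioxide–pyridine complex, [O-]S(=O)(=O)[n+]1ccccc1
Why: O-Sulfation of the primary alcohol with the SO3·pyridine complex should be much faster than C-sulfonation of the furan at this temperature, and brief cation exchange gives the hydrogen sulfate.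

**Compound list**

1 | methyl (R)-3-hydroxy-2-methylpropanoate | C[C@H](CO)C(=O)OC | starting material
2 | methyl (R)-3-[(tert-butyldimethylsilyl)oxy]-2-methylpropanoate | C[C@H](CO[Si](C)(C)C(C)(C)C)C(=O)OC | intermediate
3 | (R)-3-[(tert-butyldimethylsilyl)oxy]-2-methylpropanal | C[C@H](CO[Si](C)(C)C(C)(C)C)C=O | intermediate
4 | (S)-tert-butyldimethyl[(2-methylbut-3-yn-1-yl)oxy]silane | C[C@H](CO[Si](C)(C)C(C)(C)C)C#C | intermediate
5 | [(1E,3S)-4-[(tert-butyldimethylsilyl)oxy]-2,3-dimethylbut-1-en-1-yl]dimethylalane (formed in the flask) | C[C@H](CO[Si](C)(C)C(C)(C)C)/C(C)=C/[Al](C)C | intermediate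
6 | tert-butyl{[(2S,3E)-4-iodo-2,3-dimethylbut-3-en-1-yl]oxy}dimethylsilane | C[C@H](CO[Si](C)(C)C(C)(C)C)/C(C)=C/I | intermediate
7 | (S)-4-benzyloxazolidin-2-one | O=C1N[C@@H](Cc2ccccc2)CO1 | starting material
8 | pent-4-enoyl chloride | C=CCCC(Cl)=O | starting material
9 | N-lithio derivative of 7 (formed in the flask) | [Li]N1[C@@H](Cc2ccccc2)COC1=O | intermediate
10 | (S)-4-benzyl-3-(pent-4-enoyl)oxazolidin-2-one | C=CCCC(=O)N1[C@@H](Cc2ccccc2)COC1=O | intermediate
11 | trichlorotitanium Z-enolate of 10 (formed in the flask) | C=CC/C=C(\O[Ti](Cl)(Cl)Cl)N1[C@@H](Cc2ccccc2)COC1=O | intermediate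
12 | (S)-4-benzyl-3-[(R)-2-(hydroxymethyl)pent-4-enoyl]oxazolidin-2-one | O=C([C@H](CC=C)CO)N1[C@@H](Cc2ccccc2)COC1=O | intermediate
13 | (S)-4-benzyl-3-[(R)-2-{[(tert-butyldiphenylsilyl)oxy]methyl}pent-4-enoyl]oxazolidin-2-one | O=C([C@H](CC=C)CO[Si](c1ccccc1)(c1ccccc1)C(C)(C)C)N1[C@@H](Cc2ccccc2)COC1=O | intermediate
14 | (S)-2-{[(tert-butyldiphenylsilyl)oxy]methyl}pent-4-en-1-ol | OC[C@H](CC=C)CO[Si](c1ccccc1)(c1ccccc1)C(C)(C)C | intermediate
15 | 3-bromofuran | Brc1ccoc1 | starting material
16 | O,C-bis(9-borabicyclo[3.3.1]nonan-9-yl) adduct of 14, boron on O-1 and on C-5 (formed in the flask) | O(C[C@H](CCCB1C2CCCC1CCC2)CO[Si](c1ccccc1)(c1ccccc1)C(C)(C)C)B1C2CCCC1CCC2 | intermediate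
17 | (S)-2-{[(tert-butyldiphenylsilyl)oxy]methyl}-5-(furan-3-yl)pentan-1-ol | OC[C@H](CCCc1ccoc1)CO[Si](c1ccccc1)(c1ccccc1)C(C)(C)C | intermediate
18 | (R)-tert-butyl{[5-(furan-3-yl)-2-(iodomethyl)pentyl]oxy}diphenylsilane | IC[C@H](CCCc1ccoc1)CO[Si](c1ccccc1)(c1ccccc1)C(C)(C)C | intermediate
19 | alkylzinc iodide from 18, C–I replaced by C–ZnI (formed in the flask) | I[Zn]C[C@H](CCCc1ccoc1)CO[Si](c1ccccc1)(c1ccccc1)C(C)(C)C | intermediate
20 | tert-butyl{[(2S,3E,6S)-6-{[(tert-butyldiphenylsilyl)oxy]methyl}-9-(furan-3-yl)-2,3-dimethylnon-3-en-1-yl]oxy}dimethylsilane | C[C@H](CO[Si](C)(C)C(C)(C)C)/C(C)=C/C[C@H](CCCc1ccoc1)CO[Si](c1ccccc1)(c1ccccc1)C(C)(C)C | intermediate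
21 | (2S,3E,6S)-6-{[(tert-butyldiphenylsilyl)oxy]methyl}-9-(furan-3-yl)-2,3-dimethylnon-3-en-1-ol | OC[C@@H](C)/C(C)=C/C[C@H](CCCc1ccoc1)CO[Si](c1ccccc1)(c1ccccc1)C(C)(C)C | intermediate
22 | {[(2S,4E,6S)-7-bromo-2-[3-(furan-3-yl)propyl]-5,6-dimethylhept-4-en-1-yl]oxy}(tert-butyl)diphenylsilane | BrC[C@@H](C)/C(C)=C/C[C@H](CCCc1ccoc1)CO[Si](c1ccccc1)(c1ccccc1)C(C)(C)C | intermediate
23 | 3-ethoxy-5,5-dimethylcyclohex-2-en-1-one | CCOC1=CC(=O)CC(C)(C)C1 | starting material
24 | lithium 3-ethoxy-5,5-dimethylcyclohexa-1,3-dien-1-olate (formed in the flask) | CCOC1=CC(O[Li])=CC(C)(C)C1 | intermediate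
25 | 6-[(dimethylamino)methyl]-3-ethoxy-5,5-dimethylcyclohex-2-en-1-one (racemic) | CCOC1=CC(=O)C(CN(C)C)C(C)(C)C1 | intermediate
26 | (4-ethoxy-6,6-dimethyl-2-oxocyclohex-3-en-1-yl)-N,N,N-trimethylmethanaminium iodide (formed in the flask) | CCOC1=CC(=O)C(C[N+](C)(C)C)C(C)(C)C1.[I-] | intermediate
27 | 3-ethoxy-5,5-dimethyl-6-methylidenecyclohex-2-en-1-one | CCOC1=CC(=O)C(=C)C(C)(C)C1 | intermediate
28 | Grignard reagent from 22, C–Br replaced by C–MgBr (formed in the flask) | Br[Mg]C[C@@H](C)/C(C)=C/C[C@H](CCCc1ccoc1)CO[Si](c1ccccc1)(c1ccccc1)C(C)(C)C | intermediate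
29 | bromomagnesium 5-ethoxy-3,3-dimethyl-2-[(3R,4E,7S)-7-{[(tert-butyldiphenylsilyl)oxy]methyl}-10-(furan-3-yl)-3,4-dimethyldec-4-en-1-yl]cyclohexa-1,5-dien-1-olate (formed in the flask) | CCOC1=CC(O[Mg]Br)=C(CC[C@@H](C)/C(C)=C/C[C@H](CCCc2ccoc2)CO[Si](c2ccccc2)(c2ccccc2)C(C)(C)C)C(C)(C)C1 | intermediate
30 | 5-ethoxy-3,3-dimethyl-2-[(3R,4E,7S)-7-{[(tert-butyldiphenylsilyl)oxy]methyl}-10-(furan-3-yl)-3,4-dimethyldec-4-en-1-yl]cyclohexa-1,5-dien-1-yl trifluoromethanesulfonate (formed in the flask) | CCOC1=CC(OS(=O)(=O)C(F)(F)F)=C(CC[C@@H](C)/C(C)=C/C[C@H](CCCc2ccoc2)CO[Si](c2ccccc2)(c2ccccc2)C(C)(C)C)C(C)(C)C1 | intermediate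
31 | tert-butyl{[(2S,3E)-4-[(1S,2R)-7-ethoxy-1,2,5,5-tetramethyl-1,2,3,4,5,6-hexahydronaphthalen-1-yl]-2-[3-(furan-3-yl)propyl]but-3-en-1-yl]oxy}diphenylsilane | CCOC1=CC2=C(CC[C@@H](C)[C@@]2(C)/C=C/[C@H](CCCc2ccoc2)CO[Si](c2ccccc2)(c2ccccc2)C(C)(C)C)C(C)(C)C1 | intermediate
32 | (4aS,7R,8S)-8-[(1E,3S)-3-{[(tert-butyldiphenylsilyl)oxy]methyl}-6-(furan-3-yl)hex-1-en-1-yl]-4,4,7,8-tetramethyl-4,4a,5,6,7,8-hexahydronaphthalen-2(3H)-one | C[C@@H]1CC[C@@H]2C(=CC(=O)CC2(C)C)[C@]1(C)/C=C/[C@H](CCCc1ccoc1)CO[Si](c1ccccc1)(c1ccccc1)C(C)(C)C | intermediate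
33 | (4aS,7R,8R)-8-[(3S)-3-{[(tert-butyldiphenylsilyl)oxy]methyl}-6-(furan-3-yl)hexyl]-4,4,7,8-tetramethyl-4,4a,5,6,7,8-hexahydronaphthalen-2(3H)-one | C[C@@H]1CC[C@@H]2C(=CC(=O)CC2(C)C)[C@]1(C)CC[C@H](CCCc1ccoc1)CO[Si](c1ccccc1)(c1ccccc1)C(C)(C)C | intermediate
34 | (4aS,7R,8R)-8-[(3S)-6-(furan-3-yl)-3-(hydroxymethyl)hexyl]-4,4,7,8-tetramethyl-4,4a,5,6,7,8-hexahydronaphthalen-2(3H)-one | C[C@@H]1CC[C@@H]2C(=CC(=O)CC2(C)C)[C@]1(C)CC[C@H](CCCc1ccoc1)CO | intermediate
35 | pyridinium salt of the target sulfate (formed in the flask) | C[C@@H]1CC[C@@H]2C(=CC(=O)CC2(C)C)[C@]1(C)CC[C@H](CCCc1ccoc1)COS(=O)(=O)[O-].c1cc[nH+]cc1 | intermediate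
36 | (2S)-5-(furan-3-yl)-2-{2-[(1R,2R,4aS)-1,2,5,5-tetramethyl-7-oxo-1,2,3,4,4a,5,6,7-octahydronaphthalen-1-yl]ethyl}pentyl hydrogen sulfate | C[C@@H]1CC[C@@H]2C(=CC(=O)CC2(C)C)[C@]1(C)CC[C@H](CCCc1ccoc1)COS(=O)(=O)O | target

**Step count**

Total steps: 20. Longest linear sequence: 14 steps (steps 5–13, then 16–20).

**Steps most likely to fail**

Step 16. The telescoped sequence may stall at the carbopalladation, because two fully substituted carbons have to be joined; the alkenylpalladium species could instead be reduced or close in the endo mode, and copper and magnesium salts carried through the flask could slow the palladium catalyst. The fallback replaces palladium by a radical closure and sets out from 22 and 27. The same copper-catalysed conjugate addition, quenched with aqueous NH4Cl, would give 6-[(3R,4E,7S)-7-{[(tert-butyldiphenylsilyl)oxy]methyl}-10-(furan-3-yl)-3,4-dimethyldec-4-en-1-yl]-3-ethoxy-5,5-dimethylcyclohex-2-en-1-one F1. Reduction with i-Bu2AlH would give the allylic alcohol F2, and dilute acid would then give, by Stork–Danheiser transposition, the 4-substituted 5,5-dimethylcyclohex-2-en-1-one F3. Hydrogen-atom-transfer-initiated radical conjugate cyclisation (Fe(acac)3, PhSiH3, EtOH, 60 °C) would place a tertiary radical at C8, which adds 6-exo to C8a and gives the decalone F4 with the side chain already saturated. Saegusa–Ito dehydrogenation (LiN(SiMe3)2, Me3SiCl; then Pd(OAc)2, MeCN) can only introduce the C1=C8a double bond, since C4 is quaternary, and the route is rejoined at 33. The radical closure has less facial bias at C8, so epimers would have to be separated.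

Step 17. Protonation at C4a may show poor facial selectivity, because the two ring-fusion epimers are close in energy and acid equilibration would not correct a mixture by much. The fallback sets C4a during ring closure instead and sets out from triflate 30, isolated after the first three stages of step 16. Mild acid (0.5 M HCl, THF, 0 °C) would hydrolyse only the enol ether and give 5,5-dimethyl-3-oxo-6-[(3R,4E,7S)-7-{[(tert-butyldiphenylsilyl)oxy]methyl}-10-(furan-3-yl)-3,4-dimethyldec-4-en-1-yl]cyclohex-1-en-1-yl trifluoromethanesulfonate F5 as a mixture of epimers at the ring carbon. Mizoroki–Heck cyclisation of F5 (Pd(OAc)2, 1,3-bis(diphenylphosphino)propane, K2CO3, DMA, 75 °C) then closes ring B through a chair in which the C4a–C4 bond and the C7 methyl are both equatorial. Only the C4a epimer of the target series can adopt this geometry, while carbonate should equilibrate the γ-stereocentre of unreacted material (dynamic kinetic resolution). The route is rejoined directly at 32.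

Step 18. Reduction of the hindered trans-alkene next to the quaternary carbon may be slow or incomplete, and forcing it risks conjugate reduction of the enone. The fallback reduces the alkene before the enone is unmasked and sets out from 31. Hydrogenation with RhCl(PPh3)3 (H2, benzene, rt) should saturate the disubstituted alkene and leave the tetrasubstituted and enol-ether double bonds of the diene, to give tert-butyl{[(2S)-4-[(1R,2R)-7-ethoxy-1,2,5,5-tetramethyl-1,2,3,4,5,6-hexahydronaphthalen-1-yl]-2-[3-(furan-3-yl)propyl]butyl]oxy}diphenylsilane F6. Hydrolysis as in step 17 then rejoins the route at 33.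

**Further compounds**

F1 | step 16 | 6-[(3R,4E,7S)-7-{[(tert-butyldiphenylsilyl)oxy]methyl}-10-(furan-3-yl)-3,4-dimethyldec-4-en-1-yl]-3-ethoxy-5,5-dimethylcyclohex-2-en-1-one (C6 epimers) | CCOC1=CC(=O)C(CC[C@@H](C)/C(C)=C/C[C@H](CCCc2ccoc2)CO[Si](c2ccccc2)(c2ccccc2)C(C)(C)C)C(C)(C)C1
F2 | step 16 | 6-[(3R,4E,7S)-7-{[(tert-butyldiphenylsilyl)oxy]methyl}-10-(furan-3-yl)-3,4-dimethyldec-4-en-1-yl]-3-ethoxy-5,5-dimethylcyclohex-2-en-1-ol (mixture of ring diastereomers) | CCOC1=CC(O)C(CC[C@@H](C)/C(C)=C/C[C@H](CCCc2ccoc2)CO[Si](c2ccccc2)(c2ccccc2)C(C)(C)C)C(C)(C)C1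
F3 | step 16 | 4-[(3R,4E,7S)-7-{[(tert-butyldiphenylsilyl)oxy]methyl}-10-(furan-3-yl)-3,4-dimethyldec-4-en-1-yl]-5,5-dimethylcyclohex-2-en-1-one (C4 epimers) | O=C1C=CC(CC[C@@H](C)/C(C)=C/C[C@H](CCCc2ccoc2)CO[Si](c2ccccc2)(c2ccccc2)C(C)(C)C)C(C)(C)C1
F4 | step 16 | (7R,8R)-8-[(3S)-3-{[(tert-butyldiphenylsilyl)oxy]methyl}-6-(furan-3-yl)hexyl]-4,4,7,8-tetramethyloctahydronaphthalen-2(1H)-one (C4a and C8a not defined) | C[C@@H]1CCC2C(CC(=O)CC2(C)C)[C@]1(C)CC[C@H](CCCc1ccoc1)CO[Si](c1ccccc1)(c1ccccc1)C(C)(C)C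
F5 | step 17 | 5,5-dimethyl-3-oxo-6-[(3R,4E,7S)-7-{[(tert-butyldiphenylsilyl)oxy]methyl}-10-(furan-3-yl)-3,4-dimethyldec-4-en-1-yl]cyclohex-1-en-1-yl trifluoromethanesulfonate (C6 epimers) | O=C1C=C(OS(=O)(=O)C(F)(F)F)C(CC[C@@H](C)/C(C)=C/C[C@H](CCCc2ccoc2)CO[Si](c2ccccc2)(c2ccccc2)C(C)(C)C)C(C)(C)C1
F6 | step 18 | tert-butyl{[(2S)-4-[(1R,2R)-7-ethoxy-1,2,5,5-tetramethyl-1,2,3,4,5,6-hexahydronaphthalen-1-yl]-2-[3-(furan-3-yl)propyl]butyl]oxy}diphenylsilane | CCOC1=CC2=C(CC[C@@H](C)[C@@]2(C)CC[C@H](CCCc2ccoc2)CO[Si](c2ccccc2)(c2ccccc2)C(C)(C)C)C(C)(C)C1
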